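**Assumptions.** Target locants used throughout: C1(Et)=C2–C3(Me)–C3a–C4(Me)=C5–C6(Me)(dienyl)–C7(Me)(CO2H)–C7a. The given SMILES corresponds to (3R,3aS,6S,7R,7aR), a trans-fused ring system with C6-Me and C7-Me cis. Ylide 8 is treated as a catalogue reagent. If it is not available, it is made in one off-line step from propylidenetriphenylphosphorane and ethyl formate.

## Retrosynthetic overview
1. The C1'=C2' bond is cut by an HWE disconnection to diethyl cinnamylphosphonate and the bicyclic C6-formyl/C7-acid 14. Compound 14 comes from aldehyde/acetal 13 by oxidation and unmasking.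
2. Compound 13 comes from a light-gated intramolecular Diels–Alder reaction of the acyclic all-E tetraenal 11. This step forms C3a–C7a and C6–C7, so the cyclopentene and cyclohexene rings form together.
3. Compound 11 is built by four E-selective Wittig homologations, two in each direction outward from C3.
4. C3 is bought as (R)-Roche ester. C3a, C7a, C6 and C7 are relayed from it in the cycloaddition.

## Route

**Step 1**
Reactants: 1, methyl (R)-3-hydroxy-2-methylpropanoate
Product: 2, methyl (R)-3-[(tert-butyldimethylsilyl)oxy]-2-methylpropanoate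
Conditions: TBSCl, imidazole, CH2Cl2, 0 °C → rt
Reagents that add atoms: TBSCl, CC(C)(C)[Si](C)(C)Cl
Why: Standard O-silylation that does not touch the stereocentre.

**Step 2**
Reactants: 2
Product: 3, (R)-3-[(tert-butyldimethylsilyl)oxy]-2-methylpropanal
Conditions: DIBAL-H (1.1 equiv), CH2Cl2, −78 °C; Rochelle salt; used crude
Reagents that add atoms: none
Why: Partial ester reduction stops at the aluminium hemiacetal at −78 °C, and the α-stereocentre is kept because the aldehyde is not chromatographed.

**Step 3**
Reactants: 3; 4, 2-(triphenylphosphoranylidene)propanal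
Product: 5, (2E,4S)-5-[(tert-butyldimethylsilyl)oxy]-2,4-dimethylpent-2-enal
Conditions: 4 (1.3 equiv), toluene, 90 °C
Reagents that add atoms: 4, CC(C=O)=P(c1ccccc1)(c1ccccc1)c1ccccc1
Why: Wittig olefination with a formyl-stabilised ylide is E-selective (forms C3a=C4) and neutral, so C3 is not epimerised.

**Step 4**
Reactants: 5; 4
Product: 6, (2E,4E,6S)-7-[(tert-butyldimethylsilyl)oxy]-2,4,6-trimethylhepta-2,4-dienal
Conditions: 4 (2 equiv), toluene, 110 °C
Reagents that add atoms: 4, CC(C=O)=P(c1ccccc1)(c1ccccc1)c1ccccc1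
Why: A second stabilised-ylide Wittig forms C5=C6 as the E isomer, placing the future C6-Me "inside" and the carbonyl carbon "outside" on the diene.

**Step 5**
Reactants: 6
Product: 7, (2S,3E,5E)-7,7-dimethoxy-2,4,6-trimethylhepta-3,5-dien-1-ol
Conditions: HC(OMe)3, MeOH, CSA (10 mol %), 0 °C → rt; Et3N quench
Reagents that add atoms: trimethyl orthoformate, COC(OC)OC; methanol, CO
Why: Acid-catalysed acetalisation of the dienal, with CSA/MeOH solvolysing the primary TBS ether in the same pot; this removes the second carbonyl chromophore before the light step.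

**Step 6**
Reactants: 7; 8, 2-(triphenylphosphoranylidene)butanal
Product: 10, (2E,4S,5E,7E)-2-ethyl-9,9-dimethoxy-4,6,8-trimethylnona-2,5,7-trienal, formed via aldehyde 9, (2S,3E,5E)-7,7-dimethoxy-2,4,6-trimethylhepta-3,5-dienal (not isolated)
Conditions: DMP, pyridine, CH2Cl2, 0 °C; then 8 (2.5 equiv), 40 °C, one pot
Reagents that add atoms: 8, CCC(C=O)=P(c1ccccc1)(c1ccccc1)c1ccccc1
Why: A one-pot Dess–Martin/Wittig sequence traps the epimerisable β,γ-unsaturated aldehyde as it forms, and the pyridine buffer protects the acetal.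

**Step 7**
Reactants: 10; 4
Product: 11, (2E,4E,6S,7E,9E)-4-ethyl-11,11-dimethoxy-2,6,8,10-tetramethylundeca-2,4,7,9-tetraenal
Conditions: 4 (2 equiv), toluene, 90 °C
Reagents that add atoms: 4, CC(C=O)=P(c1ccccc1)(c1ccccc1)c1ccccc1
Why: An E-selective Wittig installs the C7=C7a enal dienophile, and the E C1=C2 tether makes 11 geometrically unable to cyclise, so it can be isolated and purified.

**Step 8 (key step)**
Reactants: 11
Product: 13, (3R,3aS,6S,7R,7aR)-6-(dimethoxymethyl)-1-ethyl-3,4,6,7-tetramethyl-3a,6,7,7a-tetrahydro-3H-indene-7-carbaldehyde, formed via the (2E,4Z)-isomer 12 (not isolated)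
Conditions: hν (365 nm LED), Ar-sparged MeCN (5 mM), NaHCO3 (s), BHT (5 mol %), 30 °C
Reagents that add atoms: none
Why: Proposed new method: a light-gated intramolecular Diels–Alder reaction in which 365 nm light is absorbed only by the n→π* band of the 2,4-dienal (the dienyl acetal and product 13 are transparent), intersystem crossing gives a twisted ³(π,π*) dienal that relaxes to E/Z mixtures, and only the contra-thermodynamic (4Z)-isomer 12 can place the enal C7=C7a over the C3a=C4–C5=C6 diene, so 12 is drained irreversibly by a [4+2] that forms C3a–C7a, C6–C7 and both rings during irradiation while (2Z)-isomers are re-excited and recycled; A1,3 strain (C3–H eclipsing C4–Me) fixes the diene face anti to the C3 methyl, the formyl-endo (trans-hydrindene) transition state sets C3a/C7a, and the E,E-diene and E-enal geometries transfer suprafacially to the cis C6-Me/C7-Me quaternary pair; the closest known reaction types are photochemical E/Z isomerisation of polyenals and thermal IMDA of preformed (Z)-tethered tetraenes.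

**Step 9**
Reactants: 13
Product: 14, (3R,3aS,6S,7R,7aR)-1-ethyl-6-formyl-3,4,6,7-tetramethyl-3a,6,7,7a-tetrahydro-3H-indene-7-carboxylic acid (expected mainly as its cyclic hydroxy-lactone tautomer)
Conditions: NaClO2, NaH2PO4, 2-methyl-2-butene, t-BuOH/H2O, 0 °C; Na2SO3 quench; then 1 M HCl/THF, rt
Reagents that add atoms: sodium chlorite, [Na+].[O-]Cl=O; water, O
Why: Pinnick oxidation converts the hindered C7 aldehyde to the acid without touching the alkenes, and after the oxidant is destroyed mild aqueous acid unmasks the C6 aldehyde with no change at any stereocentre.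

**Step 10**
Reactants: 14; 15, diethyl (E)-cinnamylphosphonate
Product: 16, 22-nor-zyggomphic acid B
Conditions: 15 (3 equiv), NaHMDS (4 equiv total), THF, −78 °C → rt; pH 4 work-up
Reagents that add atoms: 15, CCOP(=O)(OCC)C/C=C/c1ccccc1
Why: In this Horner–Wadsworth–Emmons olefination base opens the pseudo-acid to the carboxylate-aldehyde, the allylic phosphonate anion gives the new C1'=C2' bond as E with the styrenyl E bond retained, and C6 and C7 are quaternary so nothing can epimerise.

## Compound list
1 | methyl (R)-3-hydroxy-2-methylpropanoate | COC(=O)[C@H](C)CO | starting material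
2 | methyl (R)-3-(TBSO)-2-methylpropanoate | COC(=O)[C@H](C)CO[Si](C)(C)C(C)(C)C | intermediate
3 | (R)-3-(TBSO)-2-methylpropanal | O=C[C@H](C)CO[Si](C)(C)C(C)(C)C | intermediate
4 | 2-(triphenylphosphoranylidene)propanal | CC(C=O)=P(c1ccccc1)(c1ccccc1)c1ccccc1 | starting material
5 | (2E,4S)-5-(TBSO)-2,4-dimethylpent-2-enal | O=C/C(C)=C/[C@H](C)CO[Si](C)(C)C(C)(C)C | intermediate
6 | (2E,4E,6S)-7-(TBSO)-2,4,6-trimethylhepta-2,4-dienal | O=C/C(C)=C/C(C)=C/[C@H](C)CO[Si](C)(C)C(C)(C)C | intermediate
7 | (2S,3E,5E)-7,7-dimethoxy-2,4,6-trimethylhepta-3,5-dien-1-ol | OC[C@@H](C)/C=C(\C)/C=C(\C)C(OC)OC | intermediate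
8 | 2-(triphenylphosphoranylidene)butanal | CCC(C=O)=P(c1ccccc1)(c1ccccc1)c1ccccc1 | starting material
9 | (2S,3E,5E)-7,7-dimethoxy-2,4,6-trimethylhepta-3,5-dienal | O=C[C@@H](C)/C=C(\C)/C=C(\C)C(OC)OC | intermediate (not isolated)
10 | (2E,4S,5E,7E)-2-ethyl-9,9-dimethoxy-4,6,8-trimethylnona-2,5,7-trienal | O=C/C(CC)=C/[C@@H](C)/C=C(\C)/C=C(\C)C(OC)OC | intermediate
11 | (2E,4E,6S,7E,9E)-4-ethyl-11,11-dimethoxy-2,6,8,10-tetramethylundeca-2,4,7,9-tetraenal | O=C/C(C)=C/C(CC)=C/[C@@H](C)/C=C(\C)/C=C(\C)C(OC)OC | intermediate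
12 | (2E,4Z,6S,7E,9E)-isomer of 11 | O=C/C(C)=C/C(CC)=C\[C@@H](C)/C=C(\C)/C=C(\C)C(OC)OC | intermediate (transient)
13 | (3R,3aS,6S,7R,7aR)-6-(dimethoxymethyl)-1-ethyl-3,4,6,7-tetramethyl-3a,6,7,7a-tetrahydro-3H-indene-7-carbaldehyde | CCC1=C[C@@H](C)[C@@H]2C(C)=C[C@](C)(C(OC)OC)[C@](C)(C=O)[C@@H]12 | intermediate
14 | (3R,3aS,6S,7R,7aR)-1-ethyl-6-formyl-3,4,6,7-tetramethyl-3a,6,7,7a-tetrahydro-3H-indene-7-carboxylic acid | CCC1=C[C@@H](C)[C@@H]2C(C)=C[C@](C)(C=O)[C@](C)(C(=O)O)[C@@H]12 | intermediate
15 | diethyl (E)-cinnamylphosphonate | CCOP(=O)(OCC)C/C=C/c1ccccc1 | starting material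
16 | 22-nor-zyggomphic acid B, (3R,3aS,6S,7R,7aR)-1-ethyl-3,4,6,7-tetramethyl-6-[(1E,3E)-4-phenylbuta-1,3-dienyl]-3a,6,7,7a-tetrahydro-3H-indene-7-carboxylic acid | CCC1=C[C@@H](C)[C@@H]2C(C)=C[C@](C)(/C=C/C=C/c3ccccc3)[C@](C)(C(=O)O)[C@@H]12 | target

## Step count
- Total steps: 10
- Longest linear sequence: 10

## Steps most likely to fail
1. **Step 8 (the proposed new step).**
   - Risk: Competing 2E→2Z isomerisation could build a 2H-pyran reservoir or give a C7-epimeric adduct through the (2Z,4Z)-isomer.
   - Risk: Endo/exo leakage could give the cis-hydrindene, and the cycloaddition could be slow.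
   - Fallback (known chemistry): Build the Z tether deliberately. Run a Still–Gennari Z-selective HWE on 9 with ethyl 2-[bis(2,2,2-trifluoroethoxy)phosphoryl]butanoate, then DIBAL-H, MnO2 and a Wittig with 4 to reach 12. Cyclise 12 by a purely thermal IMDA at rt–60 °C. This costs two more steps.
2. **Step 6.**
   - Risk: Aldehyde 9 may epimerise or slip into conjugation during the slow Wittig reaction.
   - Fallback: Reverse the polarity so that 9 is never made. Convert 7 to the iodide and then the phosphonium salt. Treat the non-stabilised ylide with 1-(tert-butyldimethylsilyloxy)butan-2-one to give the trisubstituted allylic ether (Z-major). TBAF and MnO2 then give the enal, which rejoins the route at step 7.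
3. **Step 10.**
   - Risk: The neopentyl aldehyde is hindered and sits masked as a lactol, so olefination may stall.
   - Fallback: O-allylate the carboxylate (Cs2CO3, allyl bromide), which opens the pseudo-acid. Follow with Takai iodo-olefination to the E-vinyl iodide, Suzuki coupling with (E)-styrylboronic acid, and Pd(0) deallylation.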